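I could not make the two measured forms add up to the charge: in the maple run at 60.0 min they summed to 44.9 %, and I called that sum the pool.

| flask | starting complex | incoming ligand | remark | time |
|---|---|---|---|---|
| maple | 0.17 M | 0.50 M | run made earlier |  |
| cedar | 0.38 M | 0.50 M | run made earlier |  |
| alder | 0.25 M | 0.75 M | run made earlier |  |
| flask | 0.25 M | 0.500 M |  | 2.5 h |

| run | time / min | isomer of the product / % | complex with two exchanged / % |
|---|---|---|---|
| maple | 12.0 | 16.2 | 33.2 |
| maple | 25.0 | 25.5 | 22.7 |
| maple | 60.0 | 28.8 | 16.1 |
| maple | 120 | 26.9 | 14.0 |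
| cedar | 12.0 | 11.4 | 21.3 |
| cedar | 25.0 | 17.8 | 14.5 |
| cedar | 60.0 | 18.6 | 9.5 |
| cedar | 120 | 16.4 | 8.4 |
| alder | 12.0 | 17.9 | 33.2 |
| alder | 25.0 | 26.0 | 20.6 |
| alder | 60.0 | 29.0 | 15.5 |
| alder | 120 | 23.0 | 12.4 |

(standard deviation of a reading: 0.5 percentage points)



1. the best time, 2.5 h at the latest, for isomer of the product
2. the amount of isomer of the product, in percent of the starting complex charged, at that time

The isomer read highest at that time in each run. There the runs gave on average 0.652 for the isomer share: isomer over isomer plus complex with two exchanged. It read 0.641 in maple and 0.662 in cedar, but the cedar pool was 28.1 %.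

The flask looks like the maple run, with [incoming ligand] at 0.500 M in both. But [starting complex] is 0.25 M, not 0.17 M, so the equivalents fall to 2.00 from 2.94. I read the flask's pool on a straight line between maple and cedar, then applied the share:

pool = 44.9 % − (44.9 % − 28.1 %) × (0.25 M − 0.17 M) / (0.38 M − 0.17 M) = 38.5 %

isomer = 0.652 × 38.5 % = 25.1 %

So I put the flask's peak near 1 h, below the maple reading of 28.8 %, because its pool is smaller.

The forecast gave 23.5 % at 0.95 h, lower than my figure, holding that “excess ligand, rather than either concentration alone, sets the height of the maximum”.

The flask gave 24.2 % at 0.854 h.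

    starting complex + incoming ligand ⇌ leaving ligand + complex with one exchanged (K = 0.170, k = 0.660 M⁻¹ min⁻¹)
    complex with one exchanged + incoming ligand ⇌ leaving ligand + complex with two exchanged (K = 9.30, k = 2.20 M⁻¹ min⁻¹)
    complex with two exchanged ⇌ isomer of the product (K = 1.70, k = 0.0520 min⁻¹)
    complex with two exchanged + incoming ligand → over-reaction product (k = 0.0310 M⁻¹ min⁻¹)
    starting complex ⇌ dormant form (K = 4.40, k = 0.110 min⁻¹)

At that time the flask's isomer share was 0.630. The same flask with 1.2 M of incoming ligand reached 31.5 %, higher than the forecast's value, and its share at 2.50 h was 0.671. In the flask at 0.0188 h, starting complex had a forward half-life of 2.6 min by exchange, while complex with two exchanged had a forward half-life of 0.22 h by isomerisation, the longer of the pair. By 2.50 h complex with two exchanged was made at 0.677 of the rate at which it was used up, each step taken net.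

All runs stem from a simulated flask on assumed constants, noise included.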